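The rate constants are assumed; the run is a simulation.

The easy step comes first: the loss of J to G has a half-life of 21.4 h, far longer than either run, so we may follow J as it goes through E to Z, and Z as it goes on to Q.

common to all: J 0.10 M; E 27 µM

|  | time |
|---|---|
| ochre | 1.0 min |
| blue | 2.0 min |

    J + E → Z + E, rate k1*[J]^1.5*[E]/(1 + ([J]/Kh1)^1.5) (Kh1 = 0.19 M, k1 = 1800 /M^1.5/s)
    Z + E ⇌ Q + E, rate k2*[E]*[Z] forward; the back reaction follows from the equilibrium constant (K2 = 0.19, k2 = 190 /M/s)
    E → X (k3 = 0.0057 /s)
    J → G (k4 = 9.0 × 10⁻⁶ /s)

* which of these there is most of at the end, counted by the J in it, ochre (Q / J / Z)
* which of these there is most of at the end, counted by the J in it, blue (Q / J / Z)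
* how much there is at the end of the one of these that leads, in percent of the J charged: ochre
* how much there is at the end of the one of these that leads, in percent of the J charged: blue

Two of us argued over this, and we took the same zero for the scale: the even case, with c_J at half its charge. The half-way time, how long E held at its full charge needs to bring c_J from the charge to that mark by the integrated rate law of the first step, is 1.11 min.

One of us counted by the clock, holding E at its charge: ochre then stands at 0.905 half-way times, blue at 1.81. The other counted the decay of E to X, catalyst deactivation, with a lifetime of 2.92 min. Weighting the clock by the E still there gives a working time of 0.847 min in ochre and 1.45 min in blue, hence 0.763 and 1.31.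

Below one, J holds more than half. Above one, Z must still beat J after Q has taken its share, at most 16.0% of what has left J for Z and Q together, so the even point between J and Z lies somewhat past one. Both counts therefore say J in ochre and Z in blue, and my reckoning stops at these ratios.

The forecast sides with the second count, “with its time-integrated amount in the saturating rate law”: J at 58% in ochre, Z at 52.5% in blue.

The simulation gives J at 58.2% in ochre and Z at 51.8% in blue, where J keeps 41.3% and E is down to 50.5% of its charge. So the decay count stands for blue, and the clock count keeps the early part of ochre: at 0.500 min, E there is still at 84.3%.

In blue, with each step taken net, Z is made 8.19 times faster than it is used up at 0.588 min, and still 4.66 times faster at the end, where Q holds 6.89%.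

The neighbour like blue but with 1.1 × 10⁻⁵ M of E has the same working time and a half-way time of 2.71 min, so it stands at 0.535, below one, and J should lead. Computed, that flask holds J at 68.1% and Z at 29.7%.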